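Briarane numbering is used for every compound: C1 quaternary ring-fusion carbon (methyl C15), C2 isovalerate carbinol, C5 tertiary carbinol (methyl C16), C6=C7 enol-lactone alkene, C8=C17 butenolide alkene (methyl C18, carbonyl C19), C10 ring-fusion CH, C11=C12 ring A alkene (methyl C20), C14 acetate carbinol.

## Structural features

The target is a tricycle. Cyclohexene ring A (C1, C10–C14) is trans-fused along C1–C10 to a ten-membered carbocycle (C1–C10), which carries an α-methyl-γ-alkylidene butenolide fused across C7–C8. Three stereocentres are contiguous (C14 acetate, quaternary C1, C2 isovalerate), C10 adjoins C1 on the other side, and the tertiary carbinol C5 is isolated behind C3–C4. On ring A the C14 oxygen and the C1–C2 bond are cis, while C15 and C9 are cis to each other, so that H10 is trans to C15. The C6=C7 alkene is E by the sequence rules (lactone oxygen and C5 on opposite sides), which is the ring-cis arrangement of C5 and C8. Fragile groups are the two different esters, the tertiary allylic alcohol at C5 (vinylogous to the enol ester, so it ionises in acid), and the cross-conjugated dienyl lactone, which is open to base and to 1,6-addition. The real difficulty is closing the ten-membered ring at the hindered C1/C10 junction with C9 on the face of C15, and keeping five oxygen functions (C2, C5, C7, C12, C14) apart. The key step uses the fact that C10 is the allylic carbon of the ring A alkene. C10–C11–C12 can therefore act as an allyl unit with a leaving group at C12 and the alkene at C10=C11, and a C9 carbanion (acidified by the C8 ketone and a removable sulfone) can close C9–C10 while the alkene moves to C11=C12.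

## Logic of the disconnections

**36 back to 32.** No skeletal bond is cut. The free C5 hydroxyl is traced to silyl ether 35, and the C6=C7 alkene to the saturated butenolide 32 through 33 and 34. This keeps the acid- and base-sensitive dienyl enol lactone and the allylic tertiary alcohol out of the route until the last three steps. The forward steps must functionalise C7 and not C17 or ring A, eliminate toward C6 to the ring-cis alkene, and desilylate without acid.

**32 back to 30.** C8=C17 and the C19–O7 ester bond are cut, leaving α-hydroxy ketone 30 and a phosphonopropionic acid. An intramolecular olefination is the reliable way to a tetrasubstituted alkene at a hindered ring ketone, and the five-membered ring fixes its geometry. The butenolide shrinks to a ketol. The demand is a free C7 hydroxyl next to a still-protected C5 oxygen, hence the sterically graded silyl ethers of 29.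

**30 back to 27 (through 29 and 28).** C9–C10 is cut, which opens the ten-membered ring. The cut lies next to ring A, where the alkene supplies allyl reactivity, and next to the C8 ketone, which supplies carbanion reactivity. One ring and the C10 stereocentre are removed, and the problem becomes an open chain on a cyclohexene. The forward step must deliver C9 to C10 and not to C12, on the face cis to C15; this fixes the C12 carbonate of 27 cis to C15.

**27 back to 23 and 24.** C8–C9 is cut. Addition of the sulfonyl carbanion to an aldehyde followed by oxidation is preferred to acylation by an ester, because 23 already carries an acetate, an isovalerate and a carbonate. The gain is a commercial one-carbon piece. The demand is a C8 aldehyde released late, hence the primary silyl ether of 22.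

**22 back to 16 (through 21, 19 and 17).** Only functional groups change. The C12 oxygen and the C10=C11 alkene come from the enone through epoxide 17 and a 1,3-transposition, and the C14 acetate comes from the isopropenyl group with retention. Ring A becomes the carvone pattern. The demands are an epoxidation anti to the C14 substituent, and ozonolysis carried out while the molecule holds no other alkene (the enone is masked as the epoxide and the side chain is saturated).

**16 back to 10 and 9 (through 15, 14, 13 and 12).** C1–C15 and C1–C2 are cut. Methyl must be the last substituent introduced at C1, because the group that enters last ends up trans to the isopropenyl group, and the target needs C2 cis to the C14 oxygen. C2 is therefore attached first as an acyl group and C15 second, and the C2 carbinol is set afterwards by reduction. The demand is facial control in the alkylation of the diketone enolate and in the reduction of the C2 ketone.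

**9 back to 1 (through 7, 6, 5, 3 and 2).** The C2=C alkene of 1 becomes the aldehyde, C8 is added to the vinyl group as carbon monoxide, and the C7 oxygen is introduced α to that aldehyde. The tertiary carbinol C5 is taken from the chiral pool. The demands are linear hydroformylation and reagent-controlled α-oxygenation.

## Other disconnections considered

**Alternative 1:** The cut removes C1–C2 and C5–C6 as a [2+2] pair. Irradiation of enone A2 with 1-methylcyclobutene A3 would give the cis-anti-cis photoadduct A1. Heating would then cleave the two inner cyclobutane bonds (C1–C6 and C2–C5) and release cyclodecadienone A4.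
- In its favour: two ring bonds form in one intermolecular step from small partners, no high dilution is needed, and strain release opens the ten-membered ring. The C5 methyl and the C7 carbonyl arrive in place, and the C5=C6–C7=O enone is a direct handle for the C5 oxygen and the C6=C7 enol lactone.
- Against it here: the cycloreversion leaves C1 as an alkene carbon (C1=C2). The quaternary centre, the C2 oxygen and ring A (only C11 and C20 are present, as a ketal) would all have to be built afterwards on a flexible medium ring. Head-to-head versus head-to-tail orientation with an unsymmetrical cyclobutene, the facial bias from C10, the alkene geometry after thermolysis and Cope rearrangement of the 1,5-diene to a divinylcyclohexane are all open.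
- Comparison: this alternative is better in convergence and in the way the ring is formed (no macrocyclisation, no sulfone to remove). It is weaker in structure, since the chosen plan reaches ring closure with C1, C2, C5 and C14 already set and fixes C10 by chirality transfer. Its step count after ring formation would be higher.

**Alternative 2:** The cut is C6–C7, with a temporary O–C5 bond. Aldoxime A6 would be oxidised to the nitrile oxide, which would add across the 1,1-disubstituted C5=C6 alkene to give the isoxazoline-bridged carbocycle A5.
- In its favour: the cycloaddition forms the ring bond and installs the C5 oxygen and the C7 carbonyl level together, masked as a β-hydroxy ketone. The regiochemistry (oxygen to the substituted carbon) is reliable and esters are tolerated. The C19 ester is already cis to C7, so the route from A5 to the target (N–O cleavage, enol lactonisation) is shorter than the six steps after the palladium closure; on step economy after ring closure it is the better plan.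
- Against it here: C5 would be created during a ten-membered ring closure, with only the conformation of the forming ring to choose its face, whereas the chosen plan takes C5 from linalool. Dimerisation of the conjugated nitrile oxide and addition to the ring A alkene compete with a slow medium-ring closure. The unveiled β-hydroxy ketone can dehydrate across C5–C6. C10 must be set by other means before the key step.
- Comparison: mechanistically the concerted cycloaddition avoids the site selectivity and β-hydride problems of an allyl complex, which is an advantage. Both plans need high dilution, so they are equal there. In stereocontrol the chosen plan is stronger.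

**Alternative 3:** The cut is C4–C5, with a sacrificial C2–C7 bond. The potassium alkoxide of divinyl carbinol A8 would undergo the anionic oxy-Cope shift to the ten-membered ketone A7.
- In its favour: a six-membered ring is expanded, so no macrocyclisation is needed, and the rearrangement is driven by enolate formation. It delivers the C6=C7 enol lactone and the C5 oxygen directly. The endgame from A7 (ketone reduction, acylations, desilylation) is short; in ring formation and endgame length it is equal to or better than the chosen plan.
- Against it here: the C5 configuration and the C6=C7 geometry both depend on a chair or boat transition state and on the enol ether geometry. A8 has three contiguous fully substituted carbons (C1, C2, C7) and is itself hard to assemble. Potassium hydride excludes the acetate and the isovalerate, so C14 and C2 need protecting-group changes, and C2 must later be reduced with facial control. The butenolide can be deprotonated at C9.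
- Comparison: the chosen plan is longer after ring closure, but it has the more accessible precursor, takes C5 from the chiral pool and sets C10 by a stereospecific process.

Key step: step 19

**Remarks on the chemistry (checks and assumptions)**
- The configurations of 27 and 28 were checked against 36. C1, C2, C5, C10 and C14 agree, the C12 carbonate of 27 lies cis to C15 as the double inversion requires, and (S)-carvone and (S)-linalool have the correct sense for C14 and C5. No structure needed correction.
- Three design points differ from the simplest plan:
  1. At C1 the acyl group is introduced before the methyl group; the reverse order would put the side chain trans to the C14 oxygen.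
  2. The β-keto sulfone is built by aldehyde addition and oxidation, not by ester acylation, because three other esters are present.
  3. C7 carries a triethylsilyl ether, so that the silyl ethers at C8, C7 and C5 can be removed in that order.
- Assumption: the C7 configuration is of no consequence, because C7 becomes trigonal in step 25. It is set as R by L-proline.
- 12 and 13 are carried as mixtures at C1/C2 and 26 as a mixture at C8; these centres are reset or removed. C9 of 28 is epimerisable and is drawn as one epimer.

## Route

Step 1
Reactants: 1 (S)-linalool
Product: 2 (S)-linalool triethylsilyl ether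
Conditions: TESOTf, 2,6-lutidine, CH2Cl2, −78 → 0 °C
Reagents that add atoms: triethylsilyl trifluoromethanesulfonate, CC[Si](CC)(CC)OS(=O)(=O)C(F)(F)F
Why: Silylation of a tertiary alcohol with a silyl triflate; C5 is untouched, and the ether prevents the alcohol from closing a lactol onto the aldehydes made later.

Step 2
Reactants: 2 (S)-linalool triethylsilyl ether
Product: 3 (4S)-4,8-dimethyl-4-(triethylsilyloxy)non-7-enal
Conditions: Rh(acac)(CO)2 (0.5 mol %), Xantphos (2 mol %), CO/H2 (1:1, 20 bar), toluene, 70 °C
Reagents that add atoms: carbon monoxide, [C-]#[O+]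
Why: Rhodium-catalysed hydroformylation; a vinyl group on a fully substituted carbon can only give the linear aldehyde (C8 comes from CO) and cannot isomerise, and the trisubstituted alkene is inert under these conditions.

Step 3
Reactants: 3 (4S)-4,8-dimethyl-4-(triethylsilyloxy)non-7-enal
Product: 5 (2R,4S)-2-(anilinooxy)-4,8-dimethyl-4-(triethylsilyloxy)non-7-en-1-ol, via α-anilinooxy aldehyde 4 (not isolated)
Conditions: PhNO (slow addition), L-proline (20 mol %), CHCl3, 4 °C; then NaBH4, EtOH, 0 °C
Reagents that add atoms: nitrosobenzene, O=Nc1ccccc1
Why: Proline-catalysed α-aminoxylation of the aldehyde through its enamine, with O-selective attack on nitrosobenzene directed by the carboxylic acid; L-proline should give the 7R centre by reagent control, and immediate borohydride reduction prevents racemisation and self-condensation.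

Step 4
Reactants: 5 (2R,4S)-2-(anilinooxy)-4,8-dimethyl-4-(triethylsilyloxy)non-7-en-1-ol
Product: 6 (2R,4S)-4,8-dimethyl-4-(triethylsilyloxy)non-7-ene-1,2-diol
Conditions: Zn dust, AcOH/THF (1:4), rt
Reagents that add atoms: none
Why: Reductive cleavage of the weak N–O bond by zinc; the alkene and the hindered tertiary silyl ether should survive the short, weakly acidic treatment.

Step 5
Reactants: 6 (2R,4S)-4,8-dimethyl-4-(triethylsilyloxy)non-7-ene-1,2-diol
Product: 7 (2R,4S)-4,8-dimethyl-1,2,4-tris(triethylsilyloxy)non-7-ene
Conditions: TESCl, imidazole, DMAP (cat.), DMF, 0 °C → rt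
Reagents that add atoms: chlorotriethylsilane, CC[Si](Cl)(CC)CC
Why: Standard silylation of a primary and a secondary alcohol; the primary (C8), secondary (C7) and tertiary (C5) triethylsilyl ethers differ enough in shielding to be released later in that order.

Step 6
Reactants: 7 (2R,4S)-4,8-dimethyl-1,2,4-tris(triethylsilyloxy)non-7-ene
Product: 9 (4S,6R)-4-methyl-4,6,7-tris(triethylsilyloxy)heptanal, via ozonide 8 (not isolated)
Conditions: O3, CH2Cl2, −78 °C; then PPh3, −78 °C → rt
Reagents that add atoms: ozone, [O-][O+]=O
Why: Ozonolysis with reductive work-up of the only alkene gives the C2 aldehyde and acetone; silyl ethers are inert to ozone.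

Step 7
Reactants: 10 (S)-carvone; 9 (4S,6R)-4-methyl-4,6,7-tris(triethylsilyloxy)heptanal
Product: 12 aldol adduct (C1/C2 epimer mixture), via lithium dienolate 11 (not isolated)
Conditions: LiN(iPr)2, THF, −78 °C; then 9, −78 °C; AcOH quench at −78 °C
Reagents that add atoms: none
Why: Kinetic deprotonation of carvone at the saturated α'-carbon (the future C1) and aldol addition to the aldehyde; the configurations at C1 and C2 do not matter because both centres are set again in steps 9 and 10.

Step 8
Reactants: 12 aldol adduct (C1/C2 epimer mixture)
Product: 13 enolised 1,3-diketone (C2 and C10 carbonyls)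
Conditions: Dess–Martin periodinane, NaHCO3, CH2Cl2, 0 °C → rt
Reagents that add atoms: none
Why: Oxidation of a β-hydroxy ketone to the 1,3-diketone under buffered, non-basic conditions that avoid retro-aldol cleavage; all epimers of 12 converge to one compound.

Step 9
Reactants: 13 enolised 1,3-diketone
Product: 14 C1-methylated diketone (C15 trans to isopropenyl)
Conditions: K2CO3, MeI, acetone, rt → 40 °C
Reagents that add atoms: iodomethane, CI
Why: C-alkylation of a 1,3-diketone enolate by a soft electrophile creates the quaternary C1; the planar enolate is shielded on one face by the adjacent pseudoaxial isopropenyl group at C14, so methyl should enter trans to it and leave the acyl group (C2) cis to the future C14 oxygen.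

Step 10
Reactants: 14 C1-methylated diketone
Product: 15 (2S)-C2 alcohol
Conditions: Zn(BH4)2, Et2O, −30 → 0 °C
Reagents that add atoms: none
Why: Chelation-controlled reduction of a non-enolisable 1,3-diketone: zinc bridges the C2 and C10 carbonyl oxygens and hydride reaches the saturated, more electrophilic C2 ketone from the chelate face that carries the small C15 methyl (opposite C14), which corresponds to 2S; the conjugated and more hindered C10 ketone should react more slowly.

Step 11
Reactants: 15 (2S)-C2 alcohol
Product: 16 C2 isovalerate
Conditions: isovaleric anhydride, Et3N, DMAP, CH2Cl2, rt → 40 °C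
Reagents that add atoms: isovaleric anhydride, CC(C)CC(=O)OC(=O)CC(C)C
Why: DMAP-catalysed acylation of a hindered secondary alcohol; the ester is the final C2 substituent and also blocks retro-aldol cleavage of the β-hydroxy ketone.

Step 12
Reactants: 16 C2 isovalerate
Product: 17 11,12-epoxy ketone (epoxide cis to C15)
Conditions: t-BuOOH (anhydrous), DBU, CH2Cl2, 0 °C → rt
Reagents that add atoms: tert-butyl hydroperoxide, CC(C)(C)OO
Why: Weitz–Scheffer nucleophilic epoxidation of the enone under anhydrous conditions that spare the ester and the silyl ethers; as with carvone itself, the peroxide anion should add to C12 anti to the C14 isopropenyl group, which puts the epoxide oxygen cis to C15.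

Step 13
Reactants: 17 11,12-epoxy ketone
Product: 19 C14 acetate, via α-methoxy hydroperoxide 18 (not isolated)
Conditions: O3, CH2Cl2/MeOH (4:1), NaHCO3, −78 °C; then Ac2O, Et3N, DMAP (cat.), CH2Cl2, 0 °C → rt
Reagents that add atoms: ozone, [O-][O+]=O; methanol, CO
Why: Ozonolysis of the isopropenyl group in methanol and Criegee rearrangement of the derived peracetate; C14 migrates from carbon to oxygen with retention, so the acetate (built from the old isopropenyl carbon and methyl) takes the place of the isopropenyl group, and ozone finds only one alkene because the enone is already the epoxide.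

Step 14
Reactants: 19 C14 acetate
Product: 21 C12 allylic alcohol (C10=C11), via epoxy hydrazone 20 (not isolated)
Conditions: N2H4·H2O, AcOH (cat.), MeOH, 0 °C → rt
Reagents that add atoms: none
Why: Wharton transposition: the hydrazone of the epoxy ketone opens the epoxide and loses N2, giving the C10=C11 alkene and the C12 alcohol, whose C–O bond (cis to C15) is the untouched epoxide bond; buffered hydrazine at or below room temperature should leave the acetate and the hindered isovalerate intact.

Step 15
Reactants: 21 C12 allylic alcohol
Product: 22 C12 methyl carbonate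
Conditions: ClCO2Me, pyridine, DMAP (cat.), CH2Cl2, 0 °C
Reagents that add atoms: methyl chloroformate, COC(=O)Cl
Why: Acylation of the unhindered secondary allylic alcohol; the carbonate ionises readily with zerovalent palladium and releases its own base.

Step 16
Reactants: 22 C12 methyl carbonate
Product: 23 C8 aldehyde
Conditions: (COCl)2, DMSO, CH2Cl2, −78 → −40 °C; then Et3N, −78 °C → rt
Reagents that add atoms: none
Why: Under Swern conditions a primary triethylsilyl ether is exchanged by chlorodimethylsulfonium chloride and oxidised directly to the aldehyde, while the secondary and tertiary silyl ethers, the esters and the carbonate are left alone.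

Step 17
Reactants: 23 C8 aldehyde; 24 methyl phenyl sulfone
Product: 26 β-hydroxy sulfone (C8 epimers), via lithiated methyl phenyl sulfone 25 (not isolated)
Conditions: 24, n-BuLi, THF, −78 °C; then 23, −78 °C; AcOH quench at −78 °C
Reagents that add atoms: none
Why: 1,2-Addition of a sulfone-stabilised carbanion to an aldehyde is fast at −78 °C, whereas the acetate, isovalerate and carbonate acylate such anions only at higher temperature, so C8–C9 forms chemoselectively; the cold acidic quench forestalls silyl migration from O7 to the new alkoxide.

Step 18
Reactants: 26 β-hydroxy sulfone (C8 epimers)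
Product: 27 β-keto sulfone with C12 methyl carbonate
Conditions: Dess–Martin periodinane, NaHCO3, CH2Cl2, rt
Reagents that add atoms: none
Why: Oxidation of a β-hydroxy sulfone to the β-keto sulfone under neutral conditions; both C8 epimers converge.

Step 19
Reactants: 27 β-keto sulfone with C12 methyl carbonate
Product: 28 ten-membered β-keto sulfone (C11=C12)
Conditions: Pd(PPh3)4 (10 mol %), dppe (10 mol %), THF, 65 °C, syringe-pump addition, final 2 mM
Reagents that add atoms: none
Why: Zerovalent palladium binds the C10=C11 alkene on the face opposite the C12 carbonate and ionises it with inversion to an η3-allyl complex over C10–C11–C12, releasing CO2 and methoxide, which deprotonates the β-keto sulfone at C9. The soft, doubly stabilised carbanion then attacks an allyl terminus from outside the coordination sphere, anti to the metal. The closest known reaction type is the Tsuji–Trost allylic alkylation with sulfone-stabilised carbanions, a method used for medium and large carbocycles under high dilution. The ten-membered ring closes by attack at C10 in the exo sense with respect to the allyl unit, so C11 and C12 stay outside the new ring. The new C10 centre is controlled by the C12 centre through the double inversion: C9 arrives on the face the carbonate left, cis to C15, so H10 is trans to C15 as in the target, while the C9 centre is epimerisable and is deleted in step 20. The selectivities needed are C10 over C12 and carbon over oxygen: closure onto C12 would have to span ring A from C1 to C12 in a bicyclo[8.2.2] frame, and an O-allyl enol ether, if formed, is re-ionised by the catalyst and drains to the C-alkylated ketone. The non-allylic acetate and isovalerate are inert, and the medium stays neutral because the leaving group supplies the base.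

Step 20
Reactants: 28 ten-membered β-keto sulfone
Product: 29 ten-membered C8 ketone (5,7-bis-silyl ether)
Conditions: aluminium amalgam (Al/Hg), THF/H2O (10:1), 0 °C → rt
Reagents that add atoms: none
Why: Reductive cleavage of the C–S bond of a β-keto sulfone by electron transfer; the resulting enolate is protonated to the ketone, the C9 stereocentre disappears, and esters, silyl ethers and the isolated alkene are not reduced.

Step 21
Reactants: 29 ten-membered C8 ketone
Product: 30 C7 α-hydroxy ketone
Conditions: HF·pyridine, pyridine, THF, 0 °C
Reagents that add atoms: none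
Why: Buffered fluoride should remove the secondary triethylsilyl ether next to the ketone much faster than the shielded tertiary one at C5, freeing the C7 alcohol alone.

Step 22
Reactants: 30 C7 α-hydroxy ketone
Product: 31 C7 phosphonopropionate
Conditions: 2-(diethoxyphosphoryl)propanoic acid, DCC, DMAP (cat.), CH2Cl2, 0 °C → rt
Reagents that add atoms: 2-(diethoxyphosphoryl)propanoic acid, CCOP(=O)(OCC)C(C)C(=O)O
Why: Carbodiimide esterification of the only free hydroxyl; the phosphonate carbon is an epimer mixture, which is irrelevant because it becomes C17 of the alkene.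

Step 23
Reactants: 31 C7 phosphonopropionate
Product: 32 butenolide (C8=C17; C7–H)
Conditions: LiCl, i-Pr2NEt, MeCN, rt
Reagents that add atoms: none
Why: Intramolecular Horner–Wadsworth–Emmons olefination: the lithium-chelated phosphonate anion attacks the C8 ketone in a five-membered closure and loss of diethyl phosphate gives the C8=C17 alkene, whose geometry is fixed by the lactone ring; the mild amine base does not touch the acetate or the isovalerate.

Step 24
Reactants: 32 butenolide
Product: 33 2-(triisopropylsilyloxy)furan
Conditions: TIPSOTf, Et3N, CH2Cl2, 0 °C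
Reagents that add atoms: triisopropylsilyl trifluoromethanesulfonate, CC(C)[Si](C(C)C)(C(C)C)OS(=O)(=O)C(F)(F)F
Why: Soft enolisation of a butenolide: O-silylation of the lactone carbonyl and loss of the γ-proton at C7 give the aromatic silyloxyfuran, whereas simple esters are not enolised by a silyl triflate and triethylamine.

Step 25
Reactants: 33 2-(triisopropylsilyloxy)furan
Product: 35 (6E)-alkylidene butenolide 5-O-triethylsilyl ether, via γ-bromobutenolide 34 (not isolated)
Conditions: NBS, THF, −78 °C; then DBU, −78 → 0 °C
Reagents that add atoms: none
Why: Electrophilic bromination of the silyloxyfuran at its most nucleophilic position C7 regenerates the butenolide as a tertiary γ-bromide, and base-induced loss of HBr can only run toward C6 because C8 is trigonal; the ring-cis (E) alkene, with C5 and C8 on the same side, is the less strained isomer in the ten-membered ring and should be the one formed.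

Step 26
Reactants: 35 (6E)-alkylidene butenolide 5-O-triethylsilyl ether
Product: 36 target CNP0208239.1
Conditions: HF·pyridine, pyridine, THF, 0 °C → rt
Reagents that add atoms: none
Why: Fluoride cleavage of the tertiary triethylsilyl ether under buffered conditions that avoid ionisation of the allylic tertiary alcohol and acyl migration.

## Compound list

1 | (S)-linalool, (3S)-3,7-dimethylocta-1,6-dien-3-ol | C=C[C@@](C)(O)CCC=C(C)C | starting material
2 | (S)-linalool triethylsilyl ether | C=C[C@@](C)(O[Si](CC)(CC)CC)CCC=C(C)C | intermediate
3 | (4S)-4,8-dimethyl-4-(triethylsilyloxy)non-7-enal (aldehyde carbon is C8) | O=CCC[C@@](C)(O[Si](CC)(CC)CC)CCC=C(C)C | intermediate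
4 | (2R,4S)-2-(anilinooxy)-4,8-dimethyl-4-(triethylsilyloxy)non-7-enal (not isolated) | O=C[C@H](ONc1ccccc1)C[C@@](C)(O[Si](CC)(CC)CC)CCC=C(C)C | intermediate
5 | (2R,4S)-2-(anilinooxy)-4,8-dimethyl-4-(triethylsilyloxy)non-7-en-1-ol | OC[C@H](ONc1ccccc1)C[C@@](C)(O[Si](CC)(CC)CC)CCC=C(C)C | intermediate
6 | (2R,4S)-4,8-dimethyl-4-(triethylsilyloxy)non-7-ene-1,2-diol | OC[C@H](O)C[C@@](C)(O[Si](CC)(CC)CC)CCC=C(C)C | intermediate
7 | (2R,4S)-4,8-dimethyl-1,2,4-tris(triethylsilyloxy)non-7-ene | CC[Si](CC)(CC)OC[C@H](O[Si](CC)(CC)CC)C[C@@](C)(O[Si](CC)(CC)CC)CCC=C(C)C | intermediate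
8 | ozonide (3,3-dimethyl-1,2,4-trioxolane) of 7 (not isolated) | CC1(C)OOC(CC[C@](C)(O[Si](CC)(CC)CC)C[C@@H](O[Si](CC)(CC)CC)CO[Si](CC)(CC)CC)O1 | intermediate
9 | (4S,6R)-4-methyl-4,6,7-tris(triethylsilyloxy)heptanal (C2–C8 piece; 5S,7R in briarane numbering) | O=CCC[C@](C)(O[Si](CC)(CC)CC)C[C@@H](O[Si](CC)(CC)CC)CO[Si](CC)(CC)CC | intermediate
10 | (S)-carvone | CC1=CC[C@@H](CC1=O)C(C)=C | starting material
11 | lithium dienolate of (S)-carvone (not isolated) | CC1=CC[C@H](C(C)=C)C=C1[O-].[Li+] | intermediate
12 | aldol adduct: carvone carrying at C1 the 1-hydroxy-4-methyl-4,6,7-tris(triethylsilyloxy)heptyl chain; C1/C2 epimer mixture | CC1=CC[C@H](C(C)=C)C(C1=O)C(O)CC[C@](C)(O[Si](CC)(CC)CC)C[C@@H](O[Si](CC)(CC)CC)CO[Si](CC)(CC)CC | intermediate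
13 | 1,3-diketone (C2 and C10 carbonyls; enolised, C1 not defined) | CC1=CC[C@H](C(C)=C)C(C1=O)C(=O)CC[C@](C)(O[Si](CC)(CC)CC)C[C@@H](O[Si](CC)(CC)CC)CO[Si](CC)(CC)CC | intermediate
14 | C1-methylated diketone; C15 trans and C2 acyl cis to the C14 isopropenyl group | CC(=C)[C@H]1CC=C(C)C(=O)[C@@]1(C)C(=O)CC[C@](C)(O[Si](CC)(CC)CC)C[C@@H](O[Si](CC)(CC)CC)CO[Si](CC)(CC)CC | intermediate
15 | C2 alcohol (2S; C1 and C2 as in the target) | CC(=C)[C@H]1CC=C(C)C(=O)[C@@]1(C)[C@@H](O)CC[C@](C)(O[Si](CC)(CC)CC)C[C@@H](O[Si](CC)(CC)CC)CO[Si](CC)(CC)CC | intermediate
16 | C2 isovalerate of 15 (C10 enone, C14 isopropenyl) | CC(=C)[C@H]1CC=C(C)C(=O)[C@@]1(C)[C@@H](OC(=O)CC(C)C)CC[C@](C)(O[Si](CC)(CC)CC)C[C@@H](O[Si](CC)(CC)CC)CO[Si](CC)(CC)CC | intermediate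
17 | 11,12-epoxy C10 ketone; epoxide trans to isopropenyl, cis to C15 | CC(=C)[C@H]1C[C@@H]2O[C@]2(C)C(=O)[C@@]1(C)[C@@H](OC(=O)CC(C)C)CC[C@](C)(O[Si](CC)(CC)CC)C[C@@H](O[Si](CC)(CC)CC)CO[Si](CC)(CC)CC | intermediate
18 | α-methoxy hydroperoxide at the former isopropenyl carbon (not isolated) | COC(C)(OO)[C@H]1C[C@@H]2O[C@]2(C)C(=O)[C@@]1(C)[C@@H](OC(=O)CC(C)C)CC[C@](C)(O[Si](CC)(CC)CC)C[C@@H](O[Si](CC)(CC)CC)CO[Si](CC)(CC)CC | intermediate
19 | C14 acetate of the 11,12-epoxy C10 ketone | CC(=O)O[C@H]1C[C@@H]2O[C@]2(C)C(=O)[C@@]1(C)[C@@H](OC(=O)CC(C)C)CC[C@](C)(O[Si](CC)(CC)CC)C[C@@H](O[Si](CC)(CC)CC)CO[Si](CC)(CC)CC | intermediate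
20 | C10 hydrazone of 19 (not isolated) | CC(=O)O[C@H]1C[C@@H]2O[C@]2(C)C(=NN)[C@@]1(C)[C@@H](OC(=O)CC(C)C)CC[C@](C)(O[Si](CC)(CC)CC)C[C@@H](O[Si](CC)(CC)CC)CO[Si](CC)(CC)CC | intermediate
21 | C12 allylic alcohol with C10=C11; hydroxyl cis to C15 | CC(=O)O[C@H]1C[C@H](O)C(C)=C[C@@]1(C)[C@@H](OC(=O)CC(C)C)CC[C@](C)(O[Si](CC)(CC)CC)C[C@@H](O[Si](CC)(CC)CC)CO[Si](CC)(CC)CC | intermediate
22 | C12 methyl carbonate of 21 | CC(=O)O[C@H]1C[C@H](OC(=O)OC)C(C)=C[C@@]1(C)[C@@H](OC(=O)CC(C)C)CC[C@](C)(O[Si](CC)(CC)CC)C[C@@H](O[Si](CC)(CC)CC)CO[Si](CC)(CC)CC | intermediate
23 | C8 aldehyde (7-O- and 5-O-triethylsilyl ethers, C12 carbonate) | CC(=O)O[C@H]1C[C@H](OC(=O)OC)C(C)=C[C@@]1(C)[C@@H](OC(=O)CC(C)C)CC[C@](C)(O[Si](CC)(CC)CC)C[C@@H](O[Si](CC)(CC)CC)C=O | intermediate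
24 | methyl phenyl sulfone | CS(=O)(=O)c1ccccc1 | starting material
25 | lithiated methyl phenyl sulfone (not isolated) | [Li+].[CH2-]S(=O)(=O)c1ccccc1 | intermediate
26 | β-hydroxy sulfone (C8 carbinol, C9 sulfone; C8 epimers) | CC(=O)O[C@H]1C[C@H](OC(=O)OC)C(C)=C[C@@]1(C)[C@@H](OC(=O)CC(C)C)CC[C@](C)(O[Si](CC)(CC)CC)C[C@@H](O[Si](CC)(CC)CC)C(O)CS(=O)(=O)c1ccccc1 | intermediate
27 | key-step precursor: ring A C12 methyl carbonate with C8 ketone and C9 phenyl sulfone | CC(=O)O[C@H]1C[C@H](OC(=O)OC)C(C)=C[C@@]1(C)[C@@H](OC(=O)CC(C)C)CC[C@](C)(O[Si](CC)(CC)CC)C[C@@H](O[Si](CC)(CC)CC)C(=O)CS(=O)(=O)c1ccccc1 | intermediate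
28 | key-step product: ten-membered β-keto sulfone with C11=C12 | CC(=O)O[C@H]1CC=C(C)[C@@H]2[C@@H](S(=O)(=O)c3ccccc3)C(=O)[C@H](O[Si](CC)(CC)CC)C[C@@](C)(O[Si](CC)(CC)CC)CC[C@H](OC(=O)CC(C)C)[C@@]12C | intermediate
29 | ten-membered C8 ketone, 5,7-bis(triethylsilyl) ether | CC(=O)O[C@H]1CC=C(C)[C@@H]2CC(=O)[C@H](O[Si](CC)(CC)CC)C[C@@](C)(O[Si](CC)(CC)CC)CC[C@H](OC(=O)CC(C)C)[C@@]12C | intermediate
30 | C7 α-hydroxy C8 ketone, 5-O-triethylsilyl ether | CC(=O)O[C@H]1CC=C(C)[C@@H]2CC(=O)[C@H](O)C[C@@](C)(O[Si](CC)(CC)CC)CC[C@H](OC(=O)CC(C)C)[C@@]12C | intermediate
31 | C7 2-(diethoxyphosphoryl)propanoate (phosphonate carbon as epimers) | CC(=O)O[C@H]1CC=C(C)[C@@H]2CC(=O)[C@H](OC(=O)C(C)P(=O)(OCC)OCC)C[C@@](C)(O[Si](CC)(CC)CC)CC[C@H](OC(=O)CC(C)C)[C@@]12C | intermediate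
32 | butenolide (C8=C17, C7–H), 5-O-triethylsilyl ether | CC(=O)O[C@H]1CC=C(C)[C@@H]2CC3=C(C)C(=O)O[C@@H]3C[C@@](C)(O[Si](CC)(CC)CC)CC[C@H](OC(=O)CC(C)C)[C@@]12C | intermediate
33 | 2-(triisopropylsilyloxy)furan (furan carbons C7, C8, C17, C19) | CC(=O)O[C@H]1CC=C(C)[C@@H]2Cc3c(C)c(O[Si](C(C)C)(C(C)C)C(C)C)oc3C[C@@](C)(O[Si](CC)(CC)CC)CC[C@H](OC(=O)CC(C)C)[C@@]12C | intermediate
34 | C7 bromobutenolide (not isolated; C7 not defined) | CC(=O)O[C@H]1CC=C(C)[C@@H]2CC3=C(C)C(=O)OC3(Br)C[C@@](C)(O[Si](CC)(CC)CC)CC[C@H](OC(=O)CC(C)C)[C@@]12C | intermediate
35 | (6E)-alkylidene butenolide, 5-O-triethylsilyl ether of the target | CC(=O)O[C@H]1CC=C(C)[C@@H]2CC3=C(C)C(=O)O/C3=C/[C@@](C)(O[Si](CC)(CC)CC)CC[C@H](OC(=O)CC(C)C)[C@@]12C | intermediate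
36 | CNP0208239.1 | CC(=O)O[C@H]1CC=C(C)[C@@H]2CC3=C(C)C(=O)O/C3=C/[C@@](C)(O)CC[C@H](OC(=O)CC(C)C)[C@@]12C | target

## Step count and least certain steps

Total step count: 26. Longest linear sequence: 26 steps (1 to 36); 10 and 24 enter without prior steps.

**Step 19 (key step).** The most likely failure is slow ionisation, because the metal must bind the ring face that carries the C2 chain and the C14 acetate, followed by slow attack at the neopentyl terminus C10. That would leave time for β-hydride elimination toward C13 (diene formation) or for intermolecular alkylation at the open C12 terminus (oligomers). The fallback makes the same bond with the same chirality transfer by a sigmatropic ring contraction instead of a direct macrocyclisation. It sets out from 21. Bromoacetyl bromide and pyridine would give the C12 bromoacetate F1. Direct Swern oxidation of the primary silyl ether, as in step 16, would give the bromoacetate aldehyde F2. SmI2 in THF under high dilution would close the fourteen-membered ring by an intramolecular Reformatsky reaction to the β-hydroxy macrolactone F3, and Dess–Martin oxidation would give the macrocyclic allyl β-keto ester F4. Heating F4 in toluene or xylene (110–140 °C) should trigger the Carroll rearrangement: the [3,3] shift of the enol form makes C9–C10 suprafacially, on the face of the C12–O bond, and the β-keto acid loses CO2. The route is rejoined at 29, without the sulfone.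

**Step 10.** The likely failure is hydride attack on the wrong face of the C2 carbonyl if the zinc chelate is not dominant, or competing 1,2-reduction at C10. The fallback replaces substrate control by catalyst control: from 14, Corey–Bakshi–Shibata reduction with (R)-2-methyl-CBS-oxazaborolidine and catecholborane in toluene at −78 °C. The catalyst distinguishes the quaternary C1 side from the C3 methylene side of the C2 ketone and should give the 2S alcohol whatever the intrinsic bias. It returns to the route at 15 and makes no new compound.

**Step 14.** The likely failure is slow hydrazone formation at the C10 ketone, which is flanked by the quaternary C1 and the fully substituted epoxide carbon, with hydrazinolysis of the acetate taking over. The fallback is a radical transposition that does not need a hydrazone. From 19, NaBH4 with CeCl3·7H2O in MeOH at −40 °C would give the C10 epoxy alcohol F5 (either epimer serves). 1,1'-Thiocarbonyldiimidazole and DMAP in warm 1,2-dichloroethane would give the imidazolyl thiocarbonate F6. Bu3SnH and AIBN in toluene at 80 °C would generate the C10 radical, which opens the adjacent epoxide to the C10=C11 alkene and the C12 alkoxy radical; hydrogen transfer completes the alcohol with the C12–O bond unchanged. The route is rejoined at 21.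

**Step 21.** The likely failure is loss of both silyl ethers, since the α-keto secondary and the tertiary ether are distinguished only by shielding. The fallback accepts global desilylation and protects the tertiary alcohol again afterwards. From 29, excess HF·pyridine at room temperature would give the 5,7-diol F7. Carbodiimide esterification as in step 22 acylates only the secondary C7 hydroxyl, giving the phosphonopropionate with free C5 hydroxyl F8. TESOTf and 2,6-lutidine at −78 °C then silylate the tertiary alcohol. The route is rejoined at 31.

**Step 25.** The likely failures are poor site selectivity of the bromination (attack at C17 or at the ring A alkene) and elimination to the ring-trans isomer. The fallback is a selenoxide elimination, which is stereospecifically syn and needs no base. From 33, PhSeCl in THF at −78 °C would give the C7 phenylselenide F9. Oxidation with H2O2 and pyridine in CH2Cl2 at 0 °C gives the selenoxide, which can only eliminate toward C6. The route is rejoined at 35.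

## Further compounds

F1 | step 19 | C12 bromoacetate of 21 | CC(=O)O[C@H]1C[C@H](OC(=O)CBr)C(C)=C[C@@]1(C)[C@@H](OC(=O)CC(C)C)CC[C@](C)(O[Si](CC)(CC)CC)C[C@@H](O[Si](CC)(CC)CC)CO[Si](CC)(CC)CC
F2 | step 19 | C12 bromoacetate C8 aldehyde | CC(=O)O[C@H]1C[C@H](OC(=O)CBr)C(C)=C[C@@]1(C)[C@@H](OC(=O)CC(C)C)CC[C@](C)(O[Si](CC)(CC)CC)C[C@@H](O[Si](CC)(CC)CC)C=O
F3 | step 19 | fourteen-membered β-hydroxy macrolactone (C8 carbinol, C8 epimers) | CC(=O)O[C@H]1C[C@@H]2OC(=O)CC(O)[C@H](O[Si](CC)(CC)CC)C[C@@](C)(O[Si](CC)(CC)CC)CC[C@H](OC(=O)CC(C)C)[C@]1(C)C=C2C
F4 | step 19 | fourteen-membered allyl β-keto ester (C8 ketone) | CC(=O)O[C@H]1C[C@@H]2OC(=O)CC(=O)[C@H](O[Si](CC)(CC)CC)C[C@@](C)(O[Si](CC)(CC)CC)CC[C@H](OC(=O)CC(C)C)[C@]1(C)C=C2C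
F0 | step 10 | none | none
F5 | step 14 | C10 epoxy alcohol from 19 (C10 epimers) | CC(=O)O[C@H]1C[C@@H]2O[C@]2(C)C(O)[C@@]1(C)[C@@H](OC(=O)CC(C)C)CC[C@](C)(O[Si](CC)(CC)CC)C[C@@H](O[Si](CC)(CC)CC)CO[Si](CC)(CC)CC
F6 | step 14 | C10 O-(imidazol-1-ylthiocarbonyl) derivative of F5 | CC(=O)O[C@H]1C[C@@H]2O[C@]2(C)C(OC(=S)n3ccnc3)[C@@]1(C)[C@@H](OC(=O)CC(C)C)CC[C@](C)(O[Si](CC)(CC)CC)C[C@@H](O[Si](CC)(CC)CC)CO[Si](CC)(CC)CC
F7 | step 21 | ten-membered C8 ketone 5,7-diol | CC(=O)O[C@H]1CC=C(C)[C@@H]2CC(=O)[C@H](O)C[C@@](C)(O)CC[C@H](OC(=O)CC(C)C)[C@@]12C
F8 | step 21 | C7 phosphonopropionate with free C5 hydroxyl | CC(=O)O[C@H]1CC=C(C)[C@@H]2CC(=O)[C@H](OC(=O)C(C)P(=O)(OCC)OCC)C[C@@](C)(O)CC[C@H](OC(=O)CC(C)C)[C@@]12C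
F9 | step 25 | C7 phenylselenenyl butenolide (C7 not defined) | CC(=O)O[C@H]1CC=C(C)[C@@H]2CC3=C(C)C(=O)OC3([Se]c4ccccc4)C[C@@](C)(O[Si](CC)(CC)CC)CC[C@H](OC(=O)CC(C)C)[C@@]12C
A1 | alternative 1 | cis-anti-cis photoadduct (C1–C2 and C5–C6 formed) | O=C1CC[C@@H](C2(C)OCCO2)[C@]3(C)[C@H]4CC[C@@]4(C)[C@H]13
A2 | alternative 1 | 3-methyl-4-(2-methyl-1,3-dioxolan-2-yl)cyclohex-2-enone (C7 ketone, C1=C6) | O=C1CC[C@@H](C2(C)OCCO2)C(C)=C1
A3 | alternative 1 | 1-methylcyclobutene | CC1=CCC1
A4 | alternative 1 | cyclodeca-1,5-dienone after cycloreversion (alkene geometry left open) | O=C1CC[C@@H](C2(C)OCCO2)C(C)=CCCC(C)=C1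
A5 | alternative 2 | ten-membered carbocycle bridged by an isoxazoline between C5 and C7 | CC(=O)O[C@H]1CC=C(C)[C@@H]2C/C(=C(\C)C(=O)OC)C3=NO[C@](C)(C3)CC[C@H](OC(=O)CC(C)C)[C@@]12C
A6 | alternative 2 | open-chain C7 aldoxime with C5=C6 methylidene (oxime geometry left open) | CC(=O)O[C@H]1CC=C(C)[C@H](C/C(C=NO)=C(\C)C(=O)OC)[C@@]1(C)[C@H](CCC(C)=C)OC(=O)CC(C)C
A7 | alternative 3 | ten-membered C2 ketone with C5 silyl ether and enol lactone | CC(C)(C)[Si](C)(C)O[C@H]1CC=C(C)[C@@H]2CC3=C(C)C(=O)O/C3=C/[C@@](C)(O[Si](C(C)C)(C(C)C)C(C)C)CCC(=O)[C@@]12C
A8 | alternative 3 | tricyclic 1,2-divinyl carbinol (C2–C7 bond; C2, C7 and enol ether geometry left open) | CC(C)(C)[Si](C)(C)O[C@H]1CC=C(C)[C@@H]2CC3=C(C)C(=O)OC3(C=C(C)O[Si](C(C)C)(C(C)C)C(C)C)C(O)(C=C)[C@@]12C
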